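**Retrosynthetic overview**
- Last step: one acidolysis removes Boc, tert-butyl ester and the C9 silyl ether from the fully protected β-hydroxy ketone.
- Key bond: C13–O, made by catalyst-controlled conjugate hydroxylation of the C13=C14 aryl enone (hydroxyl carried by boron). The enone comes from a C13 aldehyde and a phenacyl ylide.
- Trienoate: C5–C6 Suzuki coupling of the alkenylborane from a C6≡C7 alkyne with a 5-iododienoate.
- C8/C9: anti-propargylation of a C9 aldehyde with a chiral allenylindium. The C10/C12 methyls come from a C2-symmetric diol made by double carboalumination–oxidation of penta-1,4-diene.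
- No ring is built; the only ring (the aryl group) is purchased.

Assumption: the SMILES is read as (2E,4E,6E,8R,9S,10R,12R,13R); catalyst antipodes are named by the induction they must give ((−)-(NMI)2ZrCl2 → (R)-2-methylalkan-1-ols), and the mirror-image catalyst is used if a model run shows the opposite sense. For the squaramide, the pseudoenantiomer that gives addition to the C13 Si face is established by a model run.

**Step 1**
Reactants: 1 penta-1,4-diene
Product: 3 (2R,4R)-2,4-dimethylpentane-1,5-diol, via bis-alane 2 (not isolated)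
Conditions: Me3Al (4 equiv), (−)-(NMI)2ZrCl2 (4 mol%), MAO (cat.), CH2Cl2, 0 °C→rt; then O2, 0 °C; aq NaOH
Reagents that add atoms: trimethylaluminium C[Al](C)C; dioxygen O=O
Why: Zr-catalysed asymmetric carboalumination (ZACA) of both vinyl groups sets C10 and C12 under catalyst control, the double addition raises ee statistically (minor meso diol removed by chromatography), and O2 oxidises the C–Al bonds to C–O without touching the stereocentres.

**Step 2**
Reactants: 3 (2R,4R)-2,4-dimethylpentane-1,5-diol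
Product: 4 (2R,4R)-2,4-dimethyl-5-[(triethylsilyl)oxy]pentan-1-ol
Conditions: NaH (1.0 equiv), THF, 0 °C→rt; TESCl (1.0 equiv)
Reagents that add atoms: chlorotriethylsilane CC[Si](Cl)(CC)CC
Why: Mono-silylation through the monosodium alkoxide; the two hydroxyls of the C2-symmetric diol are homotopic, so one mono-ether forms and no stereocentre is involved.

**Step 3**
Reactants: 4 (2R,4R)-2,4-dimethyl-5-[(triethylsilyl)oxy]pentan-1-ol
Product: 5 (2R,4R)-2,4-dimethyl-5-[(triethylsilyl)oxy]pentanal
Conditions: Dess–Martin periodinane, NaHCO3, CH2Cl2, 0 °C→rt; used crude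
Reagents that add atoms: none
Why: Buffered Dess–Martin oxidation gives the α-methyl aldehyde under non-epimerising conditions and leaves the primary TES ether intact.

**Step 4**
Reactants: 6 (S)-but-3-yn-2-ol
Product: 7 (S)-but-3-yn-2-yl methanesulfonate
Conditions: MsCl, Et3N, CH2Cl2, −78→0 °C
Reagents that add atoms: methanesulfonyl chloride CS(=O)(=O)Cl
Why: O-sulfonylation forms an O–S bond only, so the carbinol configuration is retained.

**Step 5**
Reactants: 5 (2R,4R)-2,4-dimethyl-5-[(triethylsilyl)oxy]pentanal; 7 (S)-but-3-yn-2-yl methanesulfonate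
Product: 9 (3R,4S,5R,7R)-3,5,7-trimethyl-8-[(triethylsilyl)oxy]oct-1-yn-4-ol, via allenylindium 8 (not isolated)
Conditions: Pd(dppf)Cl2 (5 mol%), InI (1.6 equiv), THF–HMPA (3:1), rt
Reagents that add atoms: none
Why: Marshall propargylation: anti-SN2′ oxidative addition of Pd(0) and transmetalation give the (M)-allenylindium, whose cyclic SE2′ addition sets C8 (R) by reagent control and C9 (S) through the anti transition state, which is also the Felkin sense relative to C10.

**Step 6**
Reactants: 9 (3R,4S,5R,7R)-3,5,7-trimethyl-8-[(triethylsilyl)oxy]oct-1-yn-4-ol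
Product: 10 (3R,4S,5R,7R)-3,5,7-trimethyl-4,8-bis[(triethylsilyl)oxy]oct-1-yne
Conditions: TESOTf, 2,6-lutidine, CH2Cl2, −78 °C
Reagents that add atoms: triethylsilyl trifluoromethanesulfonate CC[Si](CC)(CC)OS(=O)(=O)C(F)(F)F
Why: Silyl triflate silylation of the hindered secondary alcohol; the C9 oxygen must be masked because a free C9–OH would later add to the C13 enone in a 6-exo oxa-Michael reaction.

**Step 7**
Reactants: 11 tert-butyl (E)-but-2-enoate
Product: 12 tert-butyl (E)-4-oxobut-2-enoate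
Conditions: SeO2 (1.1 equiv), 1,4-dioxane, 100 °C
Reagents that add atoms: selenium dioxide O=[Se]=O
Why: Riley allylic oxidation converts the γ-methyl group into the aldehyde and keeps the E-alkene.

**Step 8**
Reactants: 12 tert-butyl (E)-4-oxobut-2-enoate
Product: 13 tert-butyl (2E,4E)-5-iodopenta-2,4-dienoate
Conditions: CrCl2 (6 equiv), CHI3 (2 equiv), THF, 0 °C→rt, dark
Reagents that add atoms: iodoform IC(I)I
Why: Takai iodo-olefination of the enal gives the (E)-vinyl iodide selectively through the gem-dichromium reagent.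

**Step 9**
Reactants: 10 (3R,4S,5R,7R)-3,5,7-trimethyl-4,8-bis[(triethylsilyl)oxy]oct-1-yne; 13 tert-butyl (2E,4E)-5-iodopenta-2,4-dienoate
Product: 15 tert-butyl (2E,4E,6E,8R,9S,10R,12R)-8,10,12-trimethyl-9,13-bis[(triethylsilyl)oxy]trideca-2,4,6-trienoate, via alkenylborane 14 (not isolated)
Conditions: Cy2BH (from BH3·SMe2 + cyclohexene, 1.2 equiv), THF, 0 °C→rt; then iodide 13, Pd(PPh3)4 (5 mol%), 3 M aq K3PO4, rt, dark
Reagents that add atoms: none
Why: syn-Hydroboration of the terminal alkyne gives the (E)-alkenylborane, and Suzuki–Miyaura coupling proceeds with retention at both partners to give the (2E,4E,6E)-trienoate; no stereocentre is affected.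

**Step 10**
Reactants: 16 tert-butyl [4-(2-bromoacetyl)phenyl]carbamate
Product: 18 tert-butyl {4-[2-(triphenyl-λ5-phosphanylidene)acetyl]phenyl}carbamate, via phosphonium bromide 17 (not isolated)
Conditions: PPh3, THF, rt; then 1 M aq NaOH, CH2Cl2, 0 °C
Reagents that add atoms: triphenylphosphine c1ccc(cc1)P(c1ccccc1)c1ccccc1
Why: SN2 quaternisation of the α-bromo ketone followed by deprotonation of the acidic phenacylphosphonium salt gives the stabilised keto-ylide.

**Step 11**
Reactants: 15 tert-butyl (2E,4E,6E,8R,9S,10R,12R)-8,10,12-trimethyl-9,13-bis[(triethylsilyl)oxy]trideca-2,4,6-trienoate; 18 tert-butyl {4-[2-(triphenyl-λ5-phosphanylidene)acetyl]phenyl}carbamate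
Product: 20 tert-butyl (2E,4E,6E,8R,9S,10R,12R,13E)-15-{4-[(tert-butoxycarbonyl)amino]phenyl}-8,10,12-trimethyl-15-oxo-9-[(triethylsilyl)oxy]pentadeca-2,4,6,13-tetraenoate, via aldehyde 19 (not isolated)
Conditions: (COCl)2 (4 equiv), DMSO (8 equiv), CH2Cl2, −78→−40 °C; Et3N, −78→0 °C; then ylide 18, rt, 16 h
Reagents that add atoms: none
Why: Swern conditions oxidise the primary TES ether directly to the aldehyde while the hindered secondary TES ether survives, and in-flask Wittig olefination with the stabilised ylide gives the E-enone without isolating the epimerisable α-methyl aldehyde.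

**Step 12**
Reactants: 20 tert-butyl (2E,4E,6E,8R,9S,10R,12R,13E)-15-{4-[(tert-butoxycarbonyl)amino]phenyl}-8,10,12-trimethyl-15-oxo-9-[(triethylsilyl)oxy]pentadeca-2,4,6,13-tetraenoate
Product: 22 tert-butyl (2E,4E,6E,8R,9S,10R,12R,13R)-15-{4-[(tert-butoxycarbonyl)amino]phenyl}-13-hydroxy-8,10,12-trimethyl-15-oxo-9-[(triethylsilyl)oxy]pentadeca-2,4,6-trienoate, via borinate ester 21 (not isolated)
Conditions: Ph2BOH (1.5 equiv), quinidine- or quinine-derived 3,5-(CF3)2C6H3-squaramide (10 mol%, pseudoenantiomer chosen for the required face of C13), PhMe, 0 °C→rt; then HOCH2CH2NH2, Et2O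
Reagents that add atoms: diphenylborinic acid OB(c1ccccc1)c1ccccc1
Why: Proposed new method: an intermolecular, catalyst-controlled conjugate hydroxylation in which the quinuclidine nitrogen turns Ph2B–OH into a tetracoordinate, O-nucleophilic hydroxyborinate next to the squaramide-bound s-cis enone, the B–OH oxygen adds to the Si face of C13 (catalyst control over the weak bias from C12, setting 13R), and proton transfer to C14 leaves the C13–O–BPh2 ester chelated to the C15 carbonyl exactly as in a boron aldolate, which supplies the driving force that plain hydration of an enone lacks and blocks retro-oxa-Michael before ethanolamine removes boron; the closest known reactions are the amine–thiourea-catalysed intramolecular oxa-Michael addition of boronic acid hemiesters to hydroxy enones and borinic-acid "ate" activation of oxygen nucleophiles.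

**Step 13**
Reactants: 22 tert-butyl (2E,4E,6E,8R,9S,10R,12R,13R)-15-{4-[(tert-butoxycarbonyl)amino]phenyl}-13-hydroxy-8,10,12-trimethyl-15-oxo-9-[(triethylsilyl)oxy]pentadeca-2,4,6-trienoate
Product: 23 mohangic acid F, (2E,4E,6E,8R,9S,10R,12R,13R)-15-(4-aminophenyl)-9,13-dihydroxy-8,10,12-trimethyl-15-oxopentadeca-2,4,6-trienoic acid
Conditions: TFA–CH2Cl2 (1:4), anisole, H2O (5 equiv), 0 °C→rt; work-up at pH 6
Reagents that add atoms: none
Why: Global acidolysis: the tert-butyl ester and Boc group leave as tert-butyl cation (with decarboxylation of the carbamic acid) and the TES ether is protodesilylated, under conditions that β-hydroxy ketones and conjugated trienes normally tolerate at 0 °C.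

**Compound list**
1 | penta-1,4-diene | C=CCC=C | starting material
2 | (2R,4R)-1,5-bis(dimethylalumanyl)-2,4-dimethylpentane | C[Al](C)C[C@H](C)C[C@@H](C)C[Al](C)C | intermediate
3 | (2R,4R)-2,4-dimethylpentane-1,5-diol | OC[C@H](C)C[C@@H](C)CO | intermediate
4 | (2R,4R)-2,4-dimethyl-5-[(triethylsilyl)oxy]pentan-1-ol | OC[C@H](C)C[C@@H](C)CO[Si](CC)(CC)CC | intermediate
5 | (2R,4R)-2,4-dimethyl-5-[(triethylsilyl)oxy]pentanal | O=C[C@H](C)C[C@@H](C)CO[Si](CC)(CC)CC | intermediate
6 | (S)-but-3-yn-2-ol | C[C@H](O)C#C | starting material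
7 | (S)-but-3-yn-2-yl methanesulfonate | C[C@H](OS(C)(=O)=O)C#C | intermediate
8 | (M)-buta-1,2-dien-1-yl(iodo)indium methanesulfonate | [H]C([In](I)OS(C)(=O)=O)=[C@@]=C([H])C | intermediate
9 | (3R,4S,5R,7R)-3,5,7-trimethyl-8-[(triethylsilyl)oxy]oct-1-yn-4-ol | C[C@H](C#C)[C@@H](O)[C@H](C)C[C@@H](C)CO[Si](CC)(CC)CC | intermediate
10 | (3R,4S,5R,7R)-3,5,7-trimethyl-4,8-bis[(triethylsilyl)oxy]oct-1-yne | C[C@H](C#C)[C@@H](O[Si](CC)(CC)CC)[C@H](C)C[C@@H](C)CO[Si](CC)(CC)CC | intermediate
11 | tert-butyl (E)-but-2-enoate | C/C=C/C(=O)OC(C)(C)C | starting material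
12 | tert-butyl (E)-4-oxobut-2-enoate | O=C/C=C/C(=O)OC(C)(C)C | intermediate
13 | tert-butyl (2E,4E)-5-iodopenta-2,4-dienoate | I/C=C/C=C/C(=O)OC(C)(C)C | intermediate
14 | dicyclohexyl{(1E,3R,4S,5R,7R)-3,5,7-trimethyl-4,8-bis[(triethylsilyl)oxy]oct-1-en-1-yl}borane | C[C@H](/C=C/B(C1CCCCC1)C1CCCCC1)[C@@H](O[Si](CC)(CC)CC)[C@H](C)C[C@@H](C)CO[Si](CC)(CC)CC | intermediate
15 | tert-butyl (2E,4E,6E,8R,9S,10R,12R)-8,10,12-trimethyl-9,13-bis[(triethylsilyl)oxy]trideca-2,4,6-trienoate | C[C@H](/C=C/C=C/C=C/C(=O)OC(C)(C)C)[C@@H](O[Si](CC)(CC)CC)[C@H](C)C[C@@H](C)CO[Si](CC)(CC)CC | intermediate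
16 | tert-butyl [4-(2-bromoacetyl)phenyl]carbamate | CC(C)(C)OC(=O)Nc1ccc(cc1)C(=O)CBr | starting material
17 | {2-[4-((tert-butoxycarbonyl)amino)phenyl]-2-oxoethyl}triphenylphosphonium bromide | CC(C)(C)OC(=O)Nc1ccc(cc1)C(=O)C[P+](c1ccccc1)(c1ccccc1)c1ccccc1.[Br-] | intermediate
18 | tert-butyl {4-[2-(triphenyl-λ5-phosphanylidene)acetyl]phenyl}carbamate | CC(C)(C)OC(=O)Nc1ccc(cc1)C(=O)C=P(c1ccccc1)(c1ccccc1)c1ccccc1 | intermediate
19 | tert-butyl (2E,4E,6E,8R,9S,10R,12R)-8,10,12-trimethyl-13-oxo-9-[(triethylsilyl)oxy]trideca-2,4,6-trienoate | C[C@H](/C=C/C=C/C=C/C(=O)OC(C)(C)C)[C@@H](O[Si](CC)(CC)CC)[C@H](C)C[C@@H](C)C=O | intermediate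
20 | tert-butyl (2E,4E,6E,8R,9S,10R,12R,13E)-15-{4-[(tert-butoxycarbonyl)amino]phenyl}-8,10,12-trimethyl-15-oxo-9-[(triethylsilyl)oxy]pentadeca-2,4,6,13-tetraenoate | C[C@H](/C=C/C=C/C=C/C(=O)OC(C)(C)C)[C@@H](O[Si](CC)(CC)CC)[C@H](C)C[C@@H](C)/C=C/C(=O)c1ccc(NC(=O)OC(C)(C)C)cc1 | intermediate
21 | tert-butyl (2E,4E,6E,8R,9S,10R,12R,13R)-15-{4-[(tert-butoxycarbonyl)amino]phenyl}-13-[(diphenylboranyl)oxy]-8,10,12-trimethyl-15-oxo-9-[(triethylsilyl)oxy]pentadeca-2,4,6-trienoate (boron chelated by the C15 carbonyl) | C[C@H](/C=C/C=C/C=C/C(=O)OC(C)(C)C)[C@@H](O[Si](CC)(CC)CC)[C@H](C)C[C@@H](C)[C@H](OB(c1ccccc1)c1ccccc1)CC(=O)c1ccc(NC(=O)OC(C)(C)C)cc1 | intermediate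
22 | tert-butyl (2E,4E,6E,8R,9S,10R,12R,13R)-15-{4-[(tert-butoxycarbonyl)amino]phenyl}-13-hydroxy-8,10,12-trimethyl-15-oxo-9-[(triethylsilyl)oxy]pentadeca-2,4,6-trienoate | C[C@H](/C=C/C=C/C=C/C(=O)OC(C)(C)C)[C@@H](O[Si](CC)(CC)CC)[C@H](C)C[C@@H](C)[C@H](O)CC(=O)c1ccc(NC(=O)OC(C)(C)C)cc1 | intermediate
23 | mohangic acid F, (2E,4E,6E,8R,9S,10R,12R,13R)-15-(4-aminophenyl)-9,13-dihydroxy-8,10,12-trimethyl-15-oxopentadeca-2,4,6-trienoic acid | C[C@H](/C=C/C=C/C=C/C(=O)O)[C@@H](O)[C@H](C)C[C@@H](C)[C@H](O)CC(=O)c1ccc(N)cc1 | target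

**Step count and risk**
Total step count: 13. Longest linear sequence: 9 (steps 1, 2, 3, 5, 6, 9, 11, 12, 13).

Step 12 is the proposed new conjugate hydroxylation and the most likely to fail, through low conversion or insufficient catalyst control at C13. The fallback uses known chemistry and sets out from enone 20. Lanthanum–BINOL nucleophilic epoxidation [La(O-iPr)3, (S)-BINOL, Ph3As=O, cumene hydroperoxide, 4 Å MS, THF, rt] gives the (13S,14R)-trans-epoxy ketone F1. Reductive cleavage of its C14–O bond with Na[PhSeB(OEt)3] [(PhSe)2, NaBH4, EtOH, AcOH, 0 °C] then comes back to the route at 22. The C13–O bond is then made in the epoxidation and the rest of the route is unchanged.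

Step 11 stacks a direct Swern oxidation of a silyl ether and a Wittig reaction in one flask; the risks are incomplete oxidation and epimerisation at C12 during the slow olefination. The fallback sets out from 15. HF·pyridine/pyridine in THF at 0 °C removes only the primary TES group to give the primary alcohol F2. Dess–Martin oxidation gives aldehyde 19, now isolated, and a separate base-free Wittig reaction with 18 in toluene at 60 °C comes back to the route at 20.

Step 13 exposes an aldol and a triene acid to TFA; the risks are dehydration to the enone followed by cyclisation of the C9 hydroxyl, and tert-butylation of the aniline or triene. The fallback sets out from 22 and unmasks in two non-protic stages. Buffered HF·pyridine (THF/pyridine, 0 °C) gives the diol F3. TMSOTf/2,6-lutidine (CH2Cl2, 0 °C) then converts the tert-butyl ester and Boc group into silyl ester and silyl carbamate, giving the persilylated intermediate F4. Methanol/aqueous citric acid hydrolyses F4, with loss of CO2, and comes back to the route at the target 23.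

**Further compounds**
F1 | step 12 | tert-butyl (2E,4E,6E,8R,9S,10R,12R,13S,14R)-15-{4-[(tert-butoxycarbonyl)amino]phenyl}-13,14-epoxy-8,10,12-trimethyl-15-oxo-9-[(triethylsilyl)oxy]pentadeca-2,4,6-trienoate | C[C@H](/C=C/C=C/C=C/C(=O)OC(C)(C)C)[C@@H](O[Si](CC)(CC)CC)[C@H](C)C[C@@H](C)[C@@H]1O[C@H]1C(=O)c1ccc(NC(=O)OC(C)(C)C)cc1
F2 | step 11 | tert-butyl (2E,4E,6E,8R,9S,10R,12R)-13-hydroxy-8,10,12-trimethyl-9-[(triethylsilyl)oxy]trideca-2,4,6-trienoate | C[C@H](/C=C/C=C/C=C/C(=O)OC(C)(C)C)[C@@H](O[Si](CC)(CC)CC)[C@H](C)C[C@@H](C)CO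
F3 | step 13 | tert-butyl (2E,4E,6E,8R,9S,10R,12R,13R)-15-{4-[(tert-butoxycarbonyl)amino]phenyl}-9,13-dihydroxy-8,10,12-trimethyl-15-oxopentadeca-2,4,6-trienoate | C[C@H](/C=C/C=C/C=C/C(=O)OC(C)(C)C)[C@@H](O)[C@H](C)C[C@@H](C)[C@H](O)CC(=O)c1ccc(NC(=O)OC(C)(C)C)cc1
F4 | step 13 | trimethylsilyl (2E,4E,6E,8R,9S,10R,12R,13R)-8,10,12-trimethyl-15-oxo-9,13-bis[(trimethylsilyl)oxy]-15-[4-({[(trimethylsilyl)oxy]carbonyl}amino)phenyl]pentadeca-2,4,6-trienoate | C[C@H](/C=C/C=C/C=C/C(=O)O[Si](C)(C)C)[C@@H](O[Si](C)(C)C)[C@H](C)C[C@@H](C)[C@H](O[Si](C)(C)C)CC(=O)c1ccc(NC(=O)O[Si](C)(C)C)cc1
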